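**Retrosynthetic overview**

1. The target is unmasked last (desilylation, 3-O-galloylation, hydrogenolysis) from a benzyl-protected luteoliflavan-(4→8)-epigallocatechin. Its upper pyran ring C is closed at O1–C2 by Mitsunobu inversion of an (R)-carbinol obtained by CBS reduction of a keto-phenol.
2. The keto-phenol comes from the ring-B aryllithium and a (4R)-5,7-bis(benzyloxy)-4-aryl-3,4-dihydrocoumarin (bond C2–C1').
3. Feature and key disconnection: in upper ring C, O1 lies between aromatic C8a of ring A and C2, while the stereocentre C4 is bonded to C4a of ring A and to C8 of lower ring D. Removing O1 from the lactone leaves a 3-arylindan-1-one (indanone C1/C2/C3/C3a/C7a = flavan C2/C3/C4/C4a/C8a), so O1–C8a is made by Baeyer–Villiger oxygen insertion.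
4. The indanone comes from a 2'-bromochalcone by asymmetric reductive Heck closure of C3–C3a, which sets C4. The chalcone comes from aldol condensation of 8-formyl benzylated, silylated epigallocatechin with 2-bromo-3,5-bis(benzyloxy)acetophenone.
5. Ring order: rings D/E/F are taken from (−)-epigallocatechin and ring A from the acetophenone; then five-membered carbocycle (step 7) → six-membered lactone (step 8) → opened with ring B (step 9) → pyran ring C (step 11).

Key step: step 8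

Remark (naming): "EGC*-8-yl" stands for (2R,3R)-5,7-bis(benzyloxy)-3-[(tert-butyldimethylsilyl)oxy]-2-[3,4,5-tris(benzyloxy)phenyl]chroman-8-yl.
Assumption (step 7): the sense of induction of the bisphosphine on this substrate cannot be predicted with certainty; the (R)-ligand is written, and its antipode is used instead if a pilot run shows the opposite sense.
Assumption (materials): 3,4,5-tris(benzyloxy)benzoic acid is bought rather than made from gallic acid.

**Route**

Step 1
Reactants: 1 (−)-epigallocatechin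
Product: 2 (2R,3R)-5,7-bis(benzyloxy)-2-[3,4,5-tris(benzyloxy)phenyl]chroman-3-ol
Conditions: BnBr (5.5 equiv), K2CO3, DMF, 0 °C → rt, Ar
Reagents that add atoms: benzyl bromide, BrCc1ccccc1
Why: Williamson O-alkylation of the five phenols by carbonate leaves the far less acidic secondary 3-OH untouched, and cold, oxygen-free conditions limit C-benzylation, C2 epimerisation and oxidation of the pyrogallol ring.

Step 2
Reactants: 2 (2R,3R)-5,7-bis(benzyloxy)-2-[3,4,5-tris(benzyloxy)phenyl]chroman-3-ol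
Product: 3 (2R,3R)-8-bromo-5,7-bis(benzyloxy)-2-[3,4,5-tris(benzyloxy)phenyl]chroman-3-ol
Conditions: NBS (1.0 equiv), CH2Cl2, −78 °C → rt
Reagents that add atoms: N-bromosuccinimide, O=C1CCC(=O)N1Br
Why: Electrophilic aromatic bromination takes place on the phloroglucinol-type ring D, which is much more nucleophilic than ring E, and C8 is the site preferred over C6 in 5,7-di-O-benzyl flavan-3-ols.

Step 3
Reactants: 3 (2R,3R)-8-bromo-5,7-bis(benzyloxy)-2-[3,4,5-tris(benzyloxy)phenyl]chroman-3-ol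
Product: 4 EGC*-8-yl bromide
Conditions: TBSCl, imidazole, DMF, rt
Reagents that add atoms: tert-butyldimethylsilyl chloride, CC(C)(C)[Si](C)(C)Cl
Why: Imidazole-promoted silylation of the only free hydroxyl gives an ether that is stable to the organolithium, base, palladium, peracid, borane and Mitsunobu steps that follow.

Step 4
Reactants: 4 EGC*-8-yl bromide
Product: 6 EGC*-8-carbaldehyde, via 8-lithio arene 5 (not isolated)
Conditions: t-BuLi (2.1 equiv), THF, −78 °C; DMF, −78 → 0 °C; H2O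
Reagents that add atoms: N,N-dimethylformamide, CN(C)C=O
Why: Bromine–lithium exchange at −78 °C is faster than ortho- or benzylic metalation, and the aryllithium 5 is formylated by DMF (Bouveault-type formylation), the exchange being established for 8-bromo benzylated flavan-3-ol silyl ethers.

Step 5
Reactants: 7 3,5-bis(benzyloxy)acetophenone
Product: 8 1-[3,5-bis(benzyloxy)-2-bromophenyl]ethan-1-one
Conditions: NBS (1.05 equiv), MeCN, 0 °C → rt, dark
Reagents that add atoms: N-bromosuccinimide, O=C1CCC(=O)N1Br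
Why: Ionic ring bromination with NBS in a polar solvent goes to C2 (para to one benzyloxy group, ortho to the other) rather than to the hindered C4 between the two ethers, as known for 3,5-dialkoxyaryl ketones, and avoids α-bromination of the methyl ketone.

Step 6
Reactants: 6 EGC*-8-carbaldehyde; 8 1-[3,5-bis(benzyloxy)-2-bromophenyl]ethan-1-one
Product: 10 (E)-1-[3,5-bis(benzyloxy)-2-bromophenyl]-3-(EGC*-8-yl)prop-2-en-1-one, via aldol adduct 9 (not isolated)
Conditions: KOH (aq), EtOH–THF, rt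
Reagents that add atoms: none
Why: Claisen–Schmidt condensation: the methyl ketone enolate adds to the non-enolisable aldehyde and the aldol 9 dehydrates by E1cB to the conjugated E-enone, while the alkyl silyl ether and the aryl bromide tolerate hydroxide at room temperature.

Step 7
Reactants: 10 (E)-1-[3,5-bis(benzyloxy)-2-bromophenyl]-3-(EGC*-8-yl)prop-2-en-1-one
Product: 11 (3R)-4,6-bis(benzyloxy)-3-(EGC*-8-yl)indan-1-one
Conditions: Pd(OAc)2 (10 mol %), (R)-3,5-Xyl-MeO-BIPHEP (12 mol %), HCO2Na (1.5 equiv, in portions), DMF–ethylene glycol 9:1, 90 °C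
Reagents that add atoms: none
Why: Asymmetric reductive Heck cyclisation of a 2'-halochalcone to a 3-arylindan-1-one: oxidative addition into the C–Br bond ortho to the acyl group, 5-endo-trig carbopalladation of the enone β-carbon and formate reduction of the palladium enolate form C3–C3a, with the C3 configuration set under catalyst control by enantioface-selective insertion in the chiral bisphosphine pocket.

Step 8
Reactants: 11 (3R)-4,6-bis(benzyloxy)-3-(EGC*-8-yl)indan-1-one
Product: 13 (4R)-5,7-bis(benzyloxy)-4-(EGC*-8-yl)chroman-2-one, via Criegee adduct 12 (not isolated)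
Conditions: mCPBA (2 equiv), NaHCO3, CH2Cl2, 0 °C → rt, dark
Reagents that add atoms: 3-chloroperoxybenzoic acid, O=C(OO)c1cccc(Cl)c1
Why: The peracid adds to the C1 carbonyl of 11 to give the tetrahedral Criegee adduct 12, in which the C1–C7a bond can lie antiperiplanar to the O–O bond, and a concerted 1,2-shift of aromatic C7a from C1 to the proximal peroxide oxygen with loss of 3-chlorobenzoate gives the aryl ester. The closest known reaction is the Baeyer–Villiger oxidation of 1-indanones, 3-aryl-1-indanones included, to 3,4-dihydrocoumarins. The six-membered lactone (O1–C2–C3–C4–C4a–C8a) is closed by ring expansion rather than by cyclisation: the five-membered carbocycle grows by one atom as the migrating aryl carbon becomes bonded to the inserted oxygen (new bond O1–C8a). No stereocentre is created, and C3 of 11, the future C4, is neither origin nor terminus of the shift and is not enolisable, so its R configuration from step 7 is carried through. Two selectivities are needed: aryl rather than CH2 migration, which rests on the higher migratory aptitude of an sp2 aryl carbon over a primary alkyl carbon and on strain relief, although the two meta benzyloxy groups give no resonance help; and oxidation of the ketone rather than of the electron-rich ether rings, which rests on bicarbonate buffering, low temperature and limited peracid.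

Step 9
Reactants: 13 (4R)-5,7-bis(benzyloxy)-4-(EGC*-8-yl)chroman-2-one; 14 4-bromo-1,2-bis(benzyloxy)benzene
Product: 17 (3R)-1-[3,4-bis(benzyloxy)phenyl]-3-[2,4-bis(benzyloxy)-6-hydroxyphenyl]-3-(EGC*-8-yl)propan-1-one, via aryllithium 15 (not isolated), via lithium hemiketalate 16 (not isolated)
Conditions: 14, n-BuLi (1.0 equiv), THF, −78 °C; add to 13, THF, −78 °C; AcOH, −78 °C
Reagents that add atoms: none
Why: Addition of the aryllithium 15 to the lactone carbonyl gives the cyclic lithium hemiketalate 16, which persists at −78 °C and so shields the carbonyl from a second addition, and the cold acetic acid quench releases the keto-phenol (the standard lactone to hydroxy-ketone conversion).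

Step 10
Reactants: 17 (3R)-1-[3,4-bis(benzyloxy)phenyl]-3-[2,4-bis(benzyloxy)-6-hydroxyphenyl]-3-(EGC*-8-yl)propan-1-one
Product: 18 (1R,3R)-1-[3,4-bis(benzyloxy)phenyl]-3-[2,4-bis(benzyloxy)-6-hydroxyphenyl]-3-(EGC*-8-yl)propan-1-ol
Conditions: (S)-Me-CBS (0.3 equiv), BH3·SMe2 (2.5 equiv), THF, −20 → 0 °C; MeOH
Reagents that add atoms: none
Why: Corey–Bakshi–Shibata reduction: with the (S)-oxazaborolidine the aryl group acts as the large substituent and hydride is delivered to the face giving the (R)-carbinol, as for acetophenone; one equivalent of borane is consumed by the phenol, and reagent control is expected to override the remote C3 centre.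

Step 11
Reactants: 18 (1R,3R)-1-[3,4-bis(benzyloxy)phenyl]-3-[2,4-bis(benzyloxy)-6-hydroxyphenyl]-3-(EGC*-8-yl)propan-1-ol
Product: 19 (2S,4R)-5,7-bis(benzyloxy)-2-[3,4-bis(benzyloxy)phenyl]-4-(EGC*-8-yl)chroman
Conditions: PPh3, DIAD, toluene–THF, 0 °C → rt
Reagents that add atoms: none
Why: Intramolecular Mitsunobu etherification: the phenol displaces the activated benzylic oxygen in a 6-exo-tet SN2 closure with inversion, which turns the (R)-carbinol into (2S) and places the 2-aryl group trans to the C4 substituent; low temperature and a weakly polar medium disfavour ionisation of the electron-rich benzylic centre.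

Step 12
Reactants: 19 (2S,4R)-5,7-bis(benzyloxy)-2-[3,4-bis(benzyloxy)phenyl]-4-(EGC*-8-yl)chroman
Product: 20 (2R,3R)-8-{(2S,4R)-5,7-bis(benzyloxy)-2-[3,4-bis(benzyloxy)phenyl]chroman-4-yl}-5,7-bis(benzyloxy)-2-[3,4,5-tris(benzyloxy)phenyl]chroman-3-ol
Conditions: TBAF, THF, rt → 40 °C
Reagents that add atoms: none
Why: Fluoride-induced cleavage of the Si–O bond frees the 3-OH without touching the benzyl ethers or the interflavan C4–C8 bond.

Step 13
Reactants: 20 (2R,3R)-8-{(2S,4R)-5,7-bis(benzyloxy)-2-[3,4-bis(benzyloxy)phenyl]chroman-4-yl}-5,7-bis(benzyloxy)-2-[3,4,5-tris(benzyloxy)phenyl]chroman-3-ol; 21 3,4,5-tris(benzyloxy)benzoic acid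
Product: 22 3-O-[3,4,5-tris(benzyloxy)benzoyl] ester of 20 (dodeca-O-benzyl target)
Conditions: DCC, DMAP, CH2Cl2, rt
Reagents that add atoms: none
Why: Steglich esterification with DMAP acyl transfer is the usual way to galloylate the hindered axial 3-OH of benzylated epicatechin-type units, and it leaves the C3 configuration unchanged because only the O–H bond reacts.

Step 14
Reactants: 22 3-O-[3,4,5-tris(benzyloxy)benzoyl] ester of 20
Product: 23 (2R,3R)-8-[(2S,4R)-2-(3,4-dihydroxyphenyl)-5,7-dihydroxychroman-4-yl]-5,7-dihydroxy-2-(3,4,5-trihydroxyphenyl)chroman-3-yl 3,4,5-trihydroxybenzoate (target)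
Conditions: H2 (1 atm), 20% Pd(OH)2/C, THF–MeOH–H2O, rt; filtration and freeze-drying under Ar
Reagents that add atoms: none
Why: Catalytic hydrogenolysis removes all twelve O-benzyl groups under neutral conditions that leave the gallate ester, the cyclic benzylic C2–O1 ethers and the C4–C8 bond intact when the reaction is stopped at full debenzylation.

**Compound list**

1 | (−)-epigallocatechin | O[C@@H]1Cc2c(O)cc(O)cc2O[C@@H]1c1cc(O)c(O)c(O)c1 | starting material
2 | (2R,3R)-5,7-bis(benzyloxy)-2-[3,4,5-tris(benzyloxy)phenyl]chroman-3-ol | O[C@@H]1Cc2c(OCc3ccccc3)cc(OCc3ccccc3)cc2O[C@@H]1c1cc(OCc2ccccc2)c(OCc2ccccc2)c(OCc2ccccc2)c1 | intermediate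
3 | (2R,3R)-8-bromo-5,7-bis(benzyloxy)-2-[3,4,5-tris(benzyloxy)phenyl]chroman-3-ol | O[C@@H]1Cc2c(OCc3ccccc3)cc(OCc3ccccc3)c(Br)c2O[C@@H]1c1cc(OCc2ccccc2)c(OCc2ccccc2)c(OCc2ccccc2)c1 | intermediate
4 | EGC*-8-yl bromide (3-O-TBS ether of 3) | CC(C)(C)[Si](C)(C)O[C@@H]1Cc2c(OCc3ccccc3)cc(OCc3ccccc3)c(Br)c2O[C@@H]1c1cc(OCc2ccccc2)c(OCc2ccccc2)c(OCc2ccccc2)c1 | intermediate
5 | EGC*-8-yllithium | CC(C)(C)[Si](C)(C)O[C@@H]1Cc2c(OCc3ccccc3)cc(OCc3ccccc3)c([Li])c2O[C@@H]1c1cc(OCc2ccccc2)c(OCc2ccccc2)c(OCc2ccccc2)c1 | intermediate (not isolated)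
6 | EGC*-8-carbaldehyde | CC(C)(C)[Si](C)(C)O[C@@H]1Cc2c(OCc3ccccc3)cc(OCc3ccccc3)c(C=O)c2O[C@@H]1c1cc(OCc2ccccc2)c(OCc2ccccc2)c(OCc2ccccc2)c1 | intermediate
7 | 3,5-bis(benzyloxy)acetophenone | CC(=O)c1cc(OCc2ccccc2)cc(OCc2ccccc2)c1 | starting material
8 | 1-[3,5-bis(benzyloxy)-2-bromophenyl]ethan-1-one | CC(=O)c1cc(OCc2ccccc2)cc(OCc2ccccc2)c1Br | intermediate
9 | 1-[3,5-bis(benzyloxy)-2-bromophenyl]-3-hydroxy-3-(EGC*-8-yl)propan-1-one (carbinol centre undefined) | CC(C)(C)[Si](C)(C)O[C@@H]1Cc2c(OCc3ccccc3)cc(OCc3ccccc3)c(C(O)CC(=O)c3cc(OCc4ccccc4)cc(OCc4ccccc4)c3Br)c2O[C@@H]1c1cc(OCc2ccccc2)c(OCc2ccccc2)c(OCc2ccccc2)c1 | intermediate (not isolated)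
10 | (E)-1-[3,5-bis(benzyloxy)-2-bromophenyl]-3-(EGC*-8-yl)prop-2-en-1-one | CC(C)(C)[Si](C)(C)O[C@@H]1Cc2c(OCc3ccccc3)cc(OCc3ccccc3)c(/C=C/C(=O)c3cc(OCc4ccccc4)cc(OCc4ccccc4)c3Br)c2O[C@@H]1c1cc(OCc2ccccc2)c(OCc2ccccc2)c(OCc2ccccc2)c1 | intermediate
11 | (3R)-4,6-bis(benzyloxy)-3-(EGC*-8-yl)indan-1-one | CC(C)(C)[Si](C)(C)O[C@@H]1Cc2c(OCc3ccccc3)cc(OCc3ccccc3)c([C@@H]3CC(=O)c4cc(OCc5ccccc5)cc(OCc5ccccc5)c43)c2O[C@@H]1c1cc(OCc2ccccc2)c(OCc2ccccc2)c(OCc2ccccc2)c1 | intermediate (key-step precursor)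
12 | (3R)-4,6-bis(benzyloxy)-1-hydroxy-3-(EGC*-8-yl)indan-1-yl 3-chloroperoxybenzoate (Criegee adduct, C1 undefined) | CC(C)(C)[Si](C)(C)O[C@@H]1Cc2c(OCc3ccccc3)cc(OCc3ccccc3)c([C@@H]3CC(O)(OOC(=O)c4cccc(Cl)c4)c4cc(OCc5ccccc5)cc(OCc5ccccc5)c43)c2O[C@@H]1c1cc(OCc2ccccc2)c(OCc2ccccc2)c(OCc2ccccc2)c1 | intermediate (not isolated)
13 | (4R)-5,7-bis(benzyloxy)-4-(EGC*-8-yl)chroman-2-one | CC(C)(C)[Si](C)(C)O[C@@H]1Cc2c(OCc3ccccc3)cc(OCc3ccccc3)c([C@@H]3CC(=O)Oc4cc(OCc5ccccc5)cc(OCc5ccccc5)c43)c2O[C@@H]1c1cc(OCc2ccccc2)c(OCc2ccccc2)c(OCc2ccccc2)c1 | intermediate (key-step product)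
14 | 4-bromo-1,2-bis(benzyloxy)benzene | Brc1ccc(OCc2ccccc2)c(OCc2ccccc2)c1 | starting material
15 | 3,4-bis(benzyloxy)phenyllithium | [Li]c1ccc(OCc2ccccc2)c(OCc2ccccc2)c1 | intermediate (not isolated)
16 | lithium (4R)-5,7-bis(benzyloxy)-2-[3,4-bis(benzyloxy)phenyl]-4-(EGC*-8-yl)chroman-2-olate (C2 undefined) | CC(C)(C)[Si](C)(C)O[C@@H]1Cc2c(OCc3ccccc3)cc(OCc3ccccc3)c([C@@H]3CC(O[Li])(c4ccc(OCc5ccccc5)c(OCc5ccccc5)c4)Oc4cc(OCc5ccccc5)cc(OCc5ccccc5)c43)c2O[C@@H]1c1cc(OCc2ccccc2)c(OCc2ccccc2)c(OCc2ccccc2)c1 | intermediate (not isolated)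
17 | (3R)-1-[3,4-bis(benzyloxy)phenyl]-3-[2,4-bis(benzyloxy)-6-hydroxyphenyl]-3-(EGC*-8-yl)propan-1-one | CC(C)(C)[Si](C)(C)O[C@@H]1Cc2c(OCc3ccccc3)cc(OCc3ccccc3)c([C@@H](c3c(O)cc(OCc4ccccc4)cc3OCc3ccccc3)CC(=O)c3ccc(OCc4ccccc4)c(OCc4ccccc4)c3)c2O[C@@H]1c1cc(OCc2ccccc2)c(OCc2ccccc2)c(OCc2ccccc2)c1 | intermediate
18 | (1R,3R)-1-[3,4-bis(benzyloxy)phenyl]-3-[2,4-bis(benzyloxy)-6-hydroxyphenyl]-3-(EGC*-8-yl)propan-1-ol | CC(C)(C)[Si](C)(C)O[C@@H]1Cc2c(OCc3ccccc3)cc(OCc3ccccc3)c([C@@H](c3c(O)cc(OCc4ccccc4)cc3OCc3ccccc3)C[C@@H](O)c3ccc(OCc4ccccc4)c(OCc4ccccc4)c3)c2O[C@@H]1c1cc(OCc2ccccc2)c(OCc2ccccc2)c(OCc2ccccc2)c1 | intermediate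
19 | (2S,4R)-5,7-bis(benzyloxy)-2-[3,4-bis(benzyloxy)phenyl]-4-(EGC*-8-yl)chroman | CC(C)(C)[Si](C)(C)O[C@@H]1Cc2c(OCc3ccccc3)cc(OCc3ccccc3)c([C@@H]3C[C@@H](c4ccc(OCc5ccccc5)c(OCc5ccccc5)c4)Oc4cc(OCc5ccccc5)cc(OCc5ccccc5)c43)c2O[C@@H]1c1cc(OCc2ccccc2)c(OCc2ccccc2)c(OCc2ccccc2)c1 | intermediate
20 | (2R,3R)-8-{(2S,4R)-5,7-bis(benzyloxy)-2-[3,4-bis(benzyloxy)phenyl]chroman-4-yl}-5,7-bis(benzyloxy)-2-[3,4,5-tris(benzyloxy)phenyl]chroman-3-ol | O[C@@H]1Cc2c(OCc3ccccc3)cc(OCc3ccccc3)c([C@@H]3C[C@@H](c4ccc(OCc5ccccc5)c(OCc5ccccc5)c4)Oc4cc(OCc5ccccc5)cc(OCc5ccccc5)c43)c2O[C@@H]1c1cc(OCc2ccccc2)c(OCc2ccccc2)c(OCc2ccccc2)c1 | intermediate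
21 | 3,4,5-tris(benzyloxy)benzoic acid | OC(=O)c1cc(OCc2ccccc2)c(OCc2ccccc2)c(OCc2ccccc2)c1 | starting material
22 | 3-O-[3,4,5-tris(benzyloxy)benzoyl] ester of 20 (dodeca-O-benzyl target) | O=C(O[C@@H]1Cc2c(OCc3ccccc3)cc(OCc3ccccc3)c([C@@H]3C[C@@H](c4ccc(OCc5ccccc5)c(OCc5ccccc5)c4)Oc4cc(OCc5ccccc5)cc(OCc5ccccc5)c43)c2O[C@@H]1c1cc(OCc2ccccc2)c(OCc2ccccc2)c(OCc2ccccc2)c1)c1cc(OCc2ccccc2)c(OCc2ccccc2)c(OCc2ccccc2)c1 | intermediate
23 | (2R,3R)-8-[(2S,4R)-2-(3,4-dihydroxyphenyl)-5,7-dihydroxychroman-4-yl]-5,7-dihydroxy-2-(3,4,5-trihydroxyphenyl)chroman-3-yl 3,4,5-trihydroxybenzoate (CNP0190017.1) | O=C(O[C@@H]1Cc2c(O)cc(O)c([C@@H]3C[C@@H](c4ccc(O)c(O)c4)Oc4cc(O)cc(O)c43)c2O[C@@H]1c1cc(O)c(O)c(O)c1)c1cc(O)c(O)c(O)c1 | target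

**Step count**

Total steps: 14. Longest linear sequence: 13 steps (from 1 through steps 1–4 and 6–14; step 5 is a one-step branch).

**Steps most likely to fail**

Step 8 (Baeyer–Villiger). The peracid may hydroxylate the electron-rich ether rings, above all at C6–H of ring D, faster than it adds to the hindered conjugated ketone. The C2 methylene may also migrate in competition with the meta-dialkoxyaryl carbon, which would give the isochromanone skeleton. The fallback makes the lactone without any oxidant and sets out from 6. Knoevenagel–Doebner condensation of 6 with malonic acid (pyridine, piperidine, 80 °C) should give (E)-3-(EGC*-8-yl)acrylic acid F1. DCC/DMAP esterification with commercial 3,5-bis(benzyloxy)phenol should give 3,5-bis(benzyloxy)phenyl (E)-3-(EGC*-8-yl)acrylate F2. Acid-mediated intramolecular hydroarylation (TFA or BF3·OEt2, CH2Cl2, 0 °C) should then close the six-membered lactone: the O-protonated cinnamate is a benzylic cation stabilised by ring D, and it is attacked by C2 of the phenyl ester ring, which is ortho and para to the two benzyloxy groups. Stereocontrol at C4 is given up in this closure, so 13 would form together with its (4S)-epimer F3. The two are diastereomers and would be separated by chromatography; a silyl ether lost in the acid would be put back with TBSCl/imidazole. The fallback returns to the route at 13.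

Step 7 (asymmetric reductive Heck). Both bond-forming carbons carry two ortho substituents, so the 5-endo insertion may be slow. Formate could then reduce the arylpalladium (hydrodebromination) or the enone first, and the facial selectivity may be poor or mismatched with the chiral flavan unit. The fallback sets out from 10. Miyaura borylation (B2pin2, PdCl2(dppf), KOAc, dioxane, 80 °C) should give (E)-1-[3,5-bis(benzyloxy)-2-(4,4,5,5-tetramethyl-1,3,2-dioxaborolan-2-yl)phenyl]-3-(EGC*-8-yl)prop-2-en-1-one F4. Rhodium-catalysed asymmetric intramolecular 1,4-addition ([Rh(C2H4)2Cl]2, a chiral phosphoramidite or BINAP, aqueous K3PO4, toluene, 80 °C) should then form C3–C3a by transmetalation and conjugate addition. This path needs no hydride source and uses a different chiral catalyst family. The fallback returns to the route at 11.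

Step 11 (Mitsunobu closure). The alkoxyphosphonium at the 3,4-dialkoxybenzylic carbon may ionise before the phenol attacks, which would erode the inversion (a 2,4-cis/trans mixture) or lead to elimination to the styrene. The fallback forms the aryl–oxygen bond O1–C8a instead and leaves the carbinol centre untouched; it sets out from 17. Triflation of the phenol (PhNTf2, Cs2CO3, DMF) should give the aryl triflate of 17, F5. CBS reduction with the (R)-oxazaborolidine (opposite hand, since no inversion follows) should give the (1S)-carbinol aryl triflate F6. Palladium-catalysed intramolecular C–O coupling (Pd2(dba)3, a bulky di-tert-butyl biarylphosphine such as t-BuBrettPhos, Cs2CO3, toluene, 80 °C) should then close ring C with retention at C2. The fallback returns to the route at 19.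

**Further compounds**

F1 | step 8 | (E)-3-(EGC*-8-yl)acrylic acid | CC(C)(C)[Si](C)(C)O[C@@H]1Cc2c(OCc3ccccc3)cc(OCc3ccccc3)c(/C=C/C(=O)O)c2O[C@@H]1c1cc(OCc2ccccc2)c(OCc2ccccc2)c(OCc2ccccc2)c1
F2 | step 8 | 3,5-bis(benzyloxy)phenyl (E)-3-(EGC*-8-yl)acrylate | CC(C)(C)[Si](C)(C)O[C@@H]1Cc2c(OCc3ccccc3)cc(OCc3ccccc3)c(/C=C/C(=O)Oc3cc(OCc4ccccc4)cc(OCc4ccccc4)c3)c2O[C@@H]1c1cc(OCc2ccccc2)c(OCc2ccccc2)c(OCc2ccccc2)c1
F3 | step 8 | (4S)-5,7-bis(benzyloxy)-4-(EGC*-8-yl)chroman-2-one (C4 epimer of 13) | CC(C)(C)[Si](C)(C)O[C@@H]1Cc2c(OCc3ccccc3)cc(OCc3ccccc3)c([C@H]3CC(=O)Oc4cc(OCc5ccccc5)cc(OCc5ccccc5)c43)c2O[C@@H]1c1cc(OCc2ccccc2)c(OCc2ccccc2)c(OCc2ccccc2)c1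
F4 | step 7 | (E)-1-[3,5-bis(benzyloxy)-2-(4,4,5,5-tetramethyl-1,3,2-dioxaborolan-2-yl)phenyl]-3-(EGC*-8-yl)prop-2-en-1-one | CC(C)(C)[Si](C)(C)O[C@@H]1Cc2c(OCc3ccccc3)cc(OCc3ccccc3)c(/C=C/C(=O)c3cc(OCc4ccccc4)cc(OCc4ccccc4)c3B3OC(C)(C)C(C)(C)O3)c2O[C@@H]1c1cc(OCc2ccccc2)c(OCc2ccccc2)c(OCc2ccccc2)c1
F5 | step 11 | aryl triflate of keto-phenol 17 | CC(C)(C)[Si](C)(C)O[C@@H]1Cc2c(OCc3ccccc3)cc(OCc3ccccc3)c([C@@H](c3c(OS(=O)(=O)C(F)(F)F)cc(OCc4ccccc4)cc3OCc3ccccc3)CC(=O)c3ccc(OCc4ccccc4)c(OCc4ccccc4)c3)c2O[C@@H]1c1cc(OCc2ccccc2)c(OCc2ccccc2)c(OCc2ccccc2)c1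
F6 | step 11 | (1S)-carbinol aryl triflate | CC(C)(C)[Si](C)(C)O[C@@H]1Cc2c(OCc3ccccc3)cc(OCc3ccccc3)c([C@@H](c3c(OS(=O)(=O)C(F)(F)F)cc(OCc4ccccc4)cc3OCc3ccccc3)C[C@H](O)c3ccc(OCc4ccccc4)c(OCc4ccccc4)c3)c2O[C@@H]1c1cc(OCc2ccccc2)c(OCc2ccccc2)c(OCc2ccccc2)c1
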